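## Retrosynthetic overview

1. Target 13 ⇐ 12 by lipase-catalysed removal of three aryl acetates at neutral pH, so the base-labile C2 centre is never exposed to base.
2. 12 ⇐ boronic acid 9 + chromone 11: the C2–C1' bond is made by Rh-catalysed asymmetric 1,4-addition, which sets the only stereocentre (2S).
3. 9 ⇐ 8-iodo-tri-O-benzylapigenin 3 + chlorophenylboronic acid 4: Suzuki coupling makes the C3'–C8'' biaryl bond, then Cl → B and Bn → Ac.
4. Rings: no ring is built. Both benzopyranone units and all aryl rings are bought preformed (1, 4, 10). The flavanone ring C arises last, by saturating the C2=C3 bond of chromone 11.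

Assumption: apigenin, 5,7-dihydroxychromone and [2-(benzyloxy)-5-chlorophenyl]boronic acid are taken as commercial; unprimed/primed locants refer to the flavanone unit, double- and triple-primed locants to the flavone unit.

## Route

Step 1
Reactants: 1 apigenin (5,7-dihydroxy-2-(4-hydroxyphenyl)-4H-chromen-4-one)
Product: 2 tri-O-benzylapigenin (5,7-bis(benzyloxy)-2-[4-(benzyloxy)phenyl]-4H-chromen-4-one)
Conditions: BnBr (4 equiv), K2CO3, Bu4NI (cat.), DMF, 80 °C
Reagents that add atoms: benzyl bromide, BrCc1ccccc1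
Why: Williamson etherification under forcing conditions also caps the chelated 5-OH, which must be alkylated so that the next substitution goes to C8 and not C6.

Step 2
Reactants: 2 tri-O-benzylapigenin
Product: 3 8-iodo-tri-O-benzylapigenin (5,7-bis(benzyloxy)-2-[4-(benzyloxy)phenyl]-8-iodo-4H-chromen-4-one)
Conditions: N-iodosuccinimide (1.1 equiv), CF3CO2H (10 mol %), CH2Cl2, 0 °C to rt, dark
Reagents that add atoms: N-iodosuccinimide, O=C1CCC(=O)N1I
Why: Electrophilic aromatic iodination; in 5-O-alkylated 5,7-dioxygenated flavones C8 (para to 5-OR, ortho to 7-OR) is the most nucleophilic position.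

Step 3
Reactants: 3 8-iodo-tri-O-benzylapigenin; 4 [2-(benzyloxy)-5-chlorophenyl]boronic acid
Product: 5 biaryl chloride (5,7-bis(benzyloxy)-8-[2-(benzyloxy)-5-chlorophenyl]-2-[4-(benzyloxy)phenyl]-4H-chromen-4-one)
Conditions: PdCl2(dppf) (5 mol %), K2CO3 (3 equiv), 4 (1.6 equiv), 1,4-dioxane/H2O 5:1, 90 °C
Reagents that add atoms: none
Why: Suzuki–Miyaura coupling; the C–I bond reacts far faster than the electron-rich C–Cl bond with this catalyst, so only the biaryl bond forms and the chloride is kept as the handle for boron.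

Step 4
Reactants: 5 biaryl chloride
Product: 6 tetrabenzyl pinacol boronate (5,7-bis(benzyloxy)-8-[2-(benzyloxy)-5-(4,4,5,5-tetramethyl-1,3,2-dioxaborolan-2-yl)phenyl]-2-[4-(benzyloxy)phenyl]-4H-chromen-4-one)
Conditions: B2pin2 (1.5 equiv), Pd2(dba)3 (2 mol %), XPhos (8 mol %), KOAc (3 equiv), 1,4-dioxane, 100 °C
Reagents that add atoms: bis(pinacolato)diboron, CC1(C)OB(OC1(C)C)B1OC(C)(C)C(C)(C)O1
Why: Miyaura borylation of an electron-rich aryl chloride, which a bulky biarylphosphine ligand makes routine; ethers and the flavone are inert.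

Step 5
Reactants: 6 tetrabenzyl pinacol boronate
Product: 7 tetrahydroxy pinacol boronate (5,7-dihydroxy-8-[2-hydroxy-5-(4,4,5,5-tetramethyl-1,3,2-dioxaborolan-2-yl)phenyl]-2-(4-hydroxyphenyl)-4H-chromen-4-one)
Conditions: H2 (1 atm), 10 % Pd/C, THF/MeOH 1:1, rt
Reagents that add atoms: none
Why: Hydrogenolysis of the four benzyl ethers is done here, before any flavanone or stereocentre exists; the C–B bond and the flavone survive 1 atm H2 at rt.

Step 6
Reactants: 7 tetrahydroxy pinacol boronate
Product: 8 triacetate pinacol boronate (7-acetoxy-8-[2-acetoxy-5-(4,4,5,5-tetramethyl-1,3,2-dioxaborolan-2-yl)phenyl]-2-(4-acetoxyphenyl)-5-hydroxy-4H-chromen-4-one)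
Conditions: Ac2O (3.3 equiv), pyridine, CH2Cl2, 0 °C; chromatography
Reagents that add atoms: acetic anhydride, CC(=O)OC(C)=O
Why: O-acylation of the three non-chelated phenols; the 5-OH hydrogen-bonded to the C4 carbonyl acylates much more slowly and stays free, so no ester is placed where a lipase would not remove it.

Step 7
Reactants: 8 triacetate pinacol boronate
Product: 9 triacetate boronic acid ({4-acetoxy-3-[7-acetoxy-2-(4-acetoxyphenyl)-5-hydroxy-4-oxo-4H-chromen-8-yl]phenyl}boronic acid)
Conditions: NaIO4 (3 equiv), 1 M aq HCl (0.5 equiv), THF/H2O 4:1, rt; used crude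
Reagents that add atoms: water, O
Why: Boronate hydrolysis driven by periodate glycol cleavage of the released pinacol gives the free boronic acid needed for base-free transmetalation; aryl acetates survive dilute acid at rt.

Step 8
Reactants: 10 5,7-dihydroxychromone (5,7-dihydroxy-4H-chromen-4-one)
Product: 11 5-hydroxy-7-methoxychromone (5-hydroxy-7-methoxy-4H-chromen-4-one)
Conditions: MeI (1.1 equiv), K2CO3 (1.2 equiv), acetone, 40 °C
Reagents that add atoms: methyl iodide, CI
Why: Williamson methylation; only the acidic 7-OH reacts, the chelated 5-OH is not alkylated under these mild conditions.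

Step 9
Reactants: 9 triacetate boronic acid; 11 5-hydroxy-7-methoxychromone
Product: 12 (2S)-flavanone triacetate ((2S)-2-{4-acetoxy-3-[7-acetoxy-2-(4-acetoxyphenyl)-5-hydroxy-4-oxo-4H-chromen-8-yl]phenyl}-5-hydroxy-7-methoxychroman-4-one)
Conditions: [Rh(OH)(cod)]2 (2.5 mol %), (S)-MeO-F12-BIPHEP (5.5 mol %), 11 (2 equiv), 1,4-dioxane/H2O 10:1, 35 °C
Reagents that add atoms: none
Why: Hayashi–Miyaura asymmetric 1,4-addition; the (S)-bisphosphine–Rh–aryl species (same sense as (S)-BINAP with cyclohexenone) delivers the aryl group to the Re face of C2 to give (2S), and the base-free medium spares the acetates and the new centre, while the 2-aryl-substituted flavone enone does not react.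

Step 10
Reactants: 12 (2S)-flavanone triacetate
Product: 13 target, (2S)-2,3-dihydroamentoflavone 7-O-methyl ether ((2S)-2-{3-[5,7-dihydroxy-2-(4-hydroxyphenyl)-4-oxo-4H-chromen-8-yl]-4-hydroxyphenyl}-5-hydroxy-7-methoxychroman-4-one)
Conditions: lipase (immobilised Burkholderia cepacia lipase, a triacylglycerol hydrolase, EC 3.1.1.3), n-BuOH (30 equiv), THF, 40 °C
Reagents that add atoms: none
Why: Lipase-catalysed transesterification (alcoholysis) of phenolic acetates, known for flavonoid acetates and for ortho-aryl phenol acetates, frees the phenols at neutral pH, so C2, which racemises by retro-oxa-Michael ring opening under basic deacetylation, is untouched.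

## Compound list

1 | apigenin | O=c1cc(-c2ccc(O)cc2)oc2cc(O)cc(O)c12 | starting material
2 | tri-O-benzylapigenin | O=c1cc(-c2ccc(OCc3ccccc3)cc2)oc2cc(OCc3ccccc3)cc(OCc3ccccc3)c12 | intermediate
3 | 8-iodo-tri-O-benzylapigenin | O=c1cc(-c2ccc(OCc3ccccc3)cc2)oc2c(I)c(OCc3ccccc3)cc(OCc3ccccc3)c12 | intermediate
4 | [2-(benzyloxy)-5-chlorophenyl]boronic acid | OB(O)c1cc(Cl)ccc1OCc1ccccc1 | starting material
5 | biaryl chloride | O=c1cc(-c2ccc(OCc3ccccc3)cc2)oc2c(-c3cc(Cl)ccc3OCc3ccccc3)c(OCc3ccccc3)cc(OCc3ccccc3)c12 | intermediate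
6 | tetrabenzyl pinacol boronate | O=c1cc(-c2ccc(OCc3ccccc3)cc2)oc2c(-c3cc(B4OC(C)(C)C(C)(C)O4)ccc3OCc3ccccc3)c(OCc3ccccc3)cc(OCc3ccccc3)c12 | intermediate
7 | tetrahydroxy pinacol boronate | O=c1cc(-c2ccc(O)cc2)oc2c(-c3cc(B4OC(C)(C)C(C)(C)O4)ccc3O)c(O)cc(O)c12 | intermediate
8 | triacetate pinacol boronate | O=c1cc(-c2ccc(OC(C)=O)cc2)oc2c(-c3cc(B4OC(C)(C)C(C)(C)O4)ccc3OC(C)=O)c(OC(C)=O)cc(O)c12 | intermediate
9 | triacetate boronic acid | O=c1cc(-c2ccc(OC(C)=O)cc2)oc2c(-c3cc(B(O)O)ccc3OC(C)=O)c(OC(C)=O)cc(O)c12 | intermediate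
10 | 5,7-dihydroxychromone | O=c1ccoc2cc(O)cc(O)c12 | starting material
11 | 5-hydroxy-7-methoxychromone | COc1cc(O)c2c(=O)ccoc2c1 | intermediate
12 | (2S)-flavanone triacetate | COc1cc(O)c2c(c1)O[C@H](c1ccc(OC(C)=O)c(-c3c(OC(C)=O)cc(O)c4c(=O)cc(-c5ccc(OC(C)=O)cc5)oc34)c1)CC2=O | intermediate
13 | (2S)-2,3-dihydroamentoflavone 7-O-methyl ether | COc1cc(O)c2c(c1)O[C@H](c1ccc(O)c(-c3c(O)cc(O)c4c(=O)cc(-c5ccc(O)cc5)oc34)c1)CC2=O | target

## Step count and risks

Total steps: 10. Longest linear sequence: 9 steps (steps 1–7, 9, 10); step 8 is a one-step side branch.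

Three steps most likely to fail:

Step 9 (asymmetric 1,4-addition). The free chelated 5-OH of 11 or protodeboronation of 9 may cut conversion. The fallback sets out from 11 and comes back at 12. Compound 11 is capped with MOMCl/NaH in DMF to give 7-methoxy-5-(methoxymethoxy)-4H-chromen-4-one F3. This non-chelated, more electrophilic chromone takes up 9 under the same Rh/(S)-bisphosphine catalysis to give the (2S)-5-O-methoxymethyl flavanone triacetate F4. Brief CF3CO2H/CH2Cl2 (1:9) at 0 °C removes the peri acetal without touching the acetates and returns 12.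

Step 10 (lipase deacetylation). The two acetates flanking the biaryl axis may be slow substrates. The fallback sets out from 12 and comes back at 13. The lipase alcoholysis is run as far as it goes, which is expected to remove the two flavone acetates and leave the (2S)-4'-O-acetyl derivative of the target F5. The last ester is then cleaved chemically by NH4OAc in MeOH/H2O at rt, a neutral transesterification that does not open the flavanone, giving 13.

Step 3 (hindered, tri-ortho-substituted Suzuki coupling). The fallback sets out from 3 and comes back at 5, replacing boron by zinc. Commercial 4-chloro-2-iodophenol is benzylated (BnBr, K2CO3, DMF) to 1-(benzyloxy)-4-chloro-2-iodobenzene F1. Iodine–magnesium exchange with iPrMgCl·LiCl in THF at −20 °C, then ZnCl2, gives [2-(benzyloxy)-5-chlorophenyl]zinc chloride F2. Negishi coupling of F2 with 3 (Pd2(dba)3, SPhos, THF, 40 °C) gives 5; this coupling tolerates the flavone carbonyl and is generally better for congested biaryls.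

## Further compounds

F1 | step 3 | 1-(benzyloxy)-4-chloro-2-iodobenzene | Clc1ccc(OCc2ccccc2)c(I)c1
F2 | step 3 | [2-(benzyloxy)-5-chlorophenyl]zinc chloride | Cl[Zn]c1cc(Cl)ccc1OCc1ccccc1
F3 | step 9 | 7-methoxy-5-(methoxymethoxy)-4H-chromen-4-one | COCOc1cc(OC)cc2occc(=O)c12
F4 | step 9 | (2S)-2-{4-acetoxy-3-[7-acetoxy-2-(4-acetoxyphenyl)-5-hydroxy-4-oxo-4H-chromen-8-yl]phenyl}-7-methoxy-5-(methoxymethoxy)chroman-4-one | COCOc1cc(OC)cc2c1C(=O)C[C@@H](c1ccc(OC(C)=O)c(-c3c(OC(C)=O)cc(O)c4c(=O)cc(-c5ccc(OC(C)=O)cc5)oc34)c1)O2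
F5 | step 10 | (2S)-2-{4-acetoxy-3-[5,7-dihydroxy-2-(4-hydroxyphenyl)-4-oxo-4H-chromen-8-yl]phenyl}-5-hydroxy-7-methoxychroman-4-one | COc1cc(O)c2c(c1)O[C@H](c1ccc(OC(C)=O)c(-c3c(O)cc(O)c4c(=O)cc(-c5ccc(O)cc5)oc34)c1)CC2=O
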